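The 1,2-dioxolane (O1–O2–C3–C4–C5) has two fully substituted carbons, C3 and C5, flanking the C4 methylene, with the acetic acid arm and the C16 chain cis. It is read as a cyclopropane C3–C4–C5 whose most substituted bond has taken up O–O. In the key step an enantiopure, ring-fused cyclopropylmethanol ionises, H2O2 opens the C3–C5 bond with inversion at C3, and the hydroperoxide closes transannularly on C5. The carbinol carbon ends as the C5 methyl group. A temporary six-membered carbocycle ties arm and chain together, enforces their cis relationship and is later cut by Baeyer–Villiger oxidation. The triene chain arrives by sp3–sp3 Suzuki coupling.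

Key step: step 4

Remark: dioxolane locants are O1, O2, C3 (bears CH2CO2H), C4, C5 (bears the chain); the facial sense of step 3 is assumed to follow the usual model for allylic alcohols, and the antipodal controller would be used if it did not.

Step 1
Reactants: 1 ethyl 2-methyl-4-oxocyclohex-2-ene-1-carboxylate (Hagemann's ester, racemic)
Product: 2 ethyl 7-methyl-1,4-dioxaspiro[4.5]dec-7-ene-8-carboxylate
Conditions: HOCH2CH2OH, p-TsOH (cat.), toluene, reflux, Dean–Stark
Reagents that add atoms: ethylene glycol, OCCO
Why: Acid-catalysed ketalisation of an enone moves the C=C out of conjugation with the former ketone, and here it should settle in the tetrasubstituted position conjugated with the ester, which erases the only stereocentre of 1 and places methyl and ester on adjacent alkene carbons.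

Step 2
Reactants: 2 ethyl 7-methyl-1,4-dioxaspiro[4.5]dec-7-ene-8-carboxylate
Product: 3 (7-methyl-1,4-dioxaspiro[4.5]dec-7-en-8-yl)methanol
Conditions: LiAlH4, Et2O, 0 °C
Reagents that add atoms: none
Why: Hydride reduction of the conjugated ester should stop at the tetrasubstituted allylic alcohol, with the ketal inert and no stereocentre formed.

Step 3
Reactants: 3 (7-methyl-1,4-dioxaspiro[4.5]dec-7-en-8-yl)methanol
Product: 4 [(1S,6R)-1-methylspiro[bicyclo[4.1.0]heptane-3,2'-[1,3]dioxolan]-6-yl]methanol
Conditions: Et2Zn, CH2I2, DME, (4S,5S)-2-butyl-N,N,N',N'-tetramethyl-1,3,2-dioxaborolane-4,5-dicarboxamide (1.2 equiv), CH2Cl2, −10 °C → rt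
Reagents that add atoms: diiodomethane, ICI
Why: In the Charette asymmetric Simmons–Smith cyclopropanation the zinc alkoxide bound to the chiral dioxaborolane delivers CH2 to one alkene face, and the syn addition sets both quaternary centres (1S,6R) at once, the cis ring fusion being the only possibility.

Step 4
Reactants: 4 [(1S,6R)-1-methylspiro[bicyclo[4.1.0]heptane-3,2'-[1,3]dioxolan]-6-yl]methanol
Product: 7 (1R,6R)-1,6-dimethyl-7,8-dioxabicyclo[4.2.1]nonan-3-one, via (7R)-7-hydroperoxy-7-methyl-9-methylidene-1,4-dioxaspiro[4.6]undecane 5 (not isolated), via (1R,6R)-1,6-dimethylspiro[7,8-dioxabicyclo[4.2.1]nonane-3,2'-[1,3]dioxolane] 6 (not isolated)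
Conditions: H2O2 (anhydrous, Et2O, 10 equiv), TfOH (0.3 equiv), CH2Cl2, −40 → 0 °C; aq. wash, then 1 M HCl, THF, rt
Reagents that add atoms: hydrogen peroxide, OO; water, O
Why: Proposed new method: acid-induced loss of water from the primary carbinol of 4 should give a cyclopropylcarbinyl (bicyclobutonium) cation, which H2O2 captures at the methyl-bearing quaternary carbon anti to the breaking ring-fusion bond to give the 3-methylenecycloheptyl hydroperoxide 5; Markovnikov protonation of its exocyclic methylene (the former carbinol carbon, now the second methyl group) then gives a tertiary cation that the OOH group traps across the ring, so that O–O is inserted into the C1–C6 bond of 4 and its three-membered ring C1–C7–C6 becomes the five-membered 1,2-dioxolane of 6, whose ketal is hydrolysed in the acidic work-up to 7. The closest known reaction types are the stereoinvertive substitution at quaternary carbons of cyclopropylcarbinyl derivatives by halide or azide, the invertive acid-promoted perhydrolysis of tertiary oxetanes, and the acid-catalysed addition of tertiary hydroperoxides to 1,1-disubstituted alkenes, whereas H2O2 as the nucleophile and the coupling of both events are new. The only ring closed is the dioxolane, by a transannular 5-exo-trig attack of the terminal peroxide oxygen on the protonated methylene carbon (cation capture). The first new stereocentre (C1 of 7, C3 of the target) is controlled by inversion at the (1S) carbon of 4, because the departing σ bond shields one face of the delocalised cation, and the second (C6 of 7, C5 of the target) is controlled by the ring, since a two-atom bridge across the 1,3-positions of the cycloheptane can only form cis. The step needs cleavage of the fully substituted fusion bond rather than the C6–C7 bond, homoallyl rather than cyclobutyl capture, and closure faster than re-ionisation of 5 to an achiral free cation: the first is secured by the tertiary character that only C1 offers, the second by the reversibility of hydroperoxide capture under acid with the dialkyl peroxide as the only exit, and the third by the proximity of OOH and methylene in the seven-membered ring. The ketal keeps C3 from enolising, so that 5 cannot lose H2O2 by β-elimination.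

Step 5
Reactants: 7 (1R,6R)-1,6-dimethyl-7,8-dioxabicyclo[4.2.1]nonan-3-one
Product: 8 (1R,7R)-1,7-dimethyl-4,8,9-trioxabicyclo[5.2.1]decan-3-one
Conditions: mCPBA, CH2Cl2, 0 °C → rt
Reagents that add atoms: 3-chloroperoxybenzoic acid, OOC(=O)c1cccc(Cl)c1
Why: In the Baeyer–Villiger oxidation C4H2 should migrate rather than C2H2, whose migratory aptitude is lowered by the electron-withdrawing β-peroxy carbon C1 and by its neopentyl crowding, while the di-tert-alkyl peroxide is inert to peracid and both stereocentres are untouched.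

Step 6
Reactants: 8 (1R,7R)-1,7-dimethyl-4,8,9-trioxabicyclo[5.2.1]decan-3-one
Product: 9 methyl 2-[(3R,5R)-5-(2-hydroxyethyl)-3,5-dimethyl-1,2-dioxolan-3-yl]acetate
Conditions: MeOH, camphorsulfonic acid (cat.), rt
Reagents that add atoms: methanol, CO
Why: Acid-catalysed transesterification should open the strained eight-membered lactone irreversibly in methanol, and acid rather than base is chosen so that the β-peroxy ester cannot epimerise at C3 by retro-oxa-Michael reaction once the tether is gone.

Step 7
Reactants: 9 methyl 2-[(3R,5R)-5-(2-hydroxyethyl)-3,5-dimethyl-1,2-dioxolan-3-yl]acetate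
Product: 11 methyl 2-[(3R,5S)-5-(2-bromoethyl)-3,5-dimethyl-1,2-dioxolan-3-yl]acetate (same spatial arrangement, descriptor changed by priority), via methyl 2-[(3R,5R)-3,5-dimethyl-5-(2-methylsulfonyloxyethyl)-1,2-dioxolan-3-yl]acetate 10 (not isolated)
Conditions: MsCl, Et3N, CH2Cl2, 0 °C; then LiBr, acetone, rt → 40 °C
Reagents that add atoms: lithium bromide, [Li+].[Br-]; methanesulfonyl chloride, CS(=O)(=O)Cl (its atoms stay only in 10)
Why: Mesylation followed by Finkelstein-type SN2 displacement at the unhindered primary carbon avoids phosphines, which could reduce the O–O bond, and touches no stereocentre.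

Step 8
Reactants: 12 7-bromohept-1-ene; 13 1-phenyl-1H-tetrazole-5-thiol
Product: 14 5-(hept-6-en-1-ylsulfanyl)-1-phenyl-1H-tetrazole
Conditions: K2CO3, acetone, reflux
Reagents that add atoms: none
Why: SN2 S-alkylation of the soft thiolate by a primary bromide is a standard entry to Julia–Kocienski reagents.

Step 9
Reactants: 14 5-(hept-6-en-1-ylsulfanyl)-1-phenyl-1H-tetrazole
Product: 15 5-(hept-6-en-1-ylsulfonyl)-1-phenyl-1H-tetrazole
Conditions: H2O2 (30 % aq.), (NH4)6Mo7O24·4H2O (cat.), EtOH, 0 °C → rt
Reagents that add atoms: hydrogen peroxide, OO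
Why: Molybdate-catalysed sulfide-to-sulfone oxidation is chemoselective for sulfur and should leave the unactivated terminal alkene unepoxidised.

Step 10
Reactants: 15 5-(hept-6-en-1-ylsulfonyl)-1-phenyl-1H-tetrazole; 16 (2E,4E)-hepta-2,4-dienal
Product: 17 (7E,9E,11E)-tetradeca-1,7,9,11-tetraene
Conditions: KHMDS, DME, −60 °C; then 16, −60 °C → rt; H2O quench
Reagents that add atoms: none
Why: The Julia–Kocienski olefination of a potassiated alkyl phenyltetrazolyl sulfone in DME should set the new C7=C8 bond E through anti addition, Smiles rearrangement and anti elimination, the other two E bonds being carried in from 16.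

Step 11
Reactants: 17 (7E,9E,11E)-tetradeca-1,7,9,11-tetraene; 11 methyl 2-[(3R,5S)-5-(2-bromoethyl)-3,5-dimethyl-1,2-dioxolan-3-yl]acetate
Product: 19 methyl 2-[(3R,5R)-5-[(9E,11E,13E)-hexadeca-9,11,13-trien-1-yl]-3,5-dimethyl-1,2-dioxolan-3-yl]acetate, via 9-[(7E,9E,11E)-tetradeca-7,9,11-trien-1-yl]-9-borabicyclo[3.3.1]nonane 18 (not isolated)
Conditions: 9-BBN-H (1.0 equiv), THF, 0 °C → rt; then 11, Pd(OAc)2 (cat.), PCy3 (cat.), K3PO4·H2O, THF, rt
Reagents that add atoms: 9-borabicyclo[3.3.1]nonane, B1C2CCCC1CCC2 (its boron unit stays only in 18)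
Why: 9-BBN should hydroborate only the monosubstituted terminal alkene of 17, and the B-alkyl Suzuki–Miyaura coupling with a primary alkyl bromide under Pd/PCy3 at room temperature forms the C2'–C3' bond without touching ester, hindered peroxide, triene or stereocentres.

Step 12
Reactants: 19 methyl 2-[(3R,5R)-5-[(9E,11E,13E)-hexadeca-9,11,13-trien-1-yl]-3,5-dimethyl-1,2-dioxolan-3-yl]acetate
Product: 20 2-[(3R,5R)-5-[(9E,11E,13E)-hexadeca-9,11,13-trien-1-yl]-3,5-dimethyl-1,2-dioxolan-3-yl]acetic acid (target)
Conditions: LiOH, THF/H2O, 0 °C; then 1 M HCl to pH 4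
Reagents that add atoms: lithium hydroxide, [Li+].[OH-]
Why: Saponification at 0 °C should be faster than α-deprotonation, so the β-peroxy ester does not open by retro-oxa-Michael reaction and C3, C5 and the triene stay untouched.

Compound list
1 | ethyl 2-methyl-4-oxocyclohex-2-ene-1-carboxylate (Hagemann's ester, racemic) | CCOC(=O)C1CCC(=O)C=C1C | starting material
2 | ethyl 7-methyl-1,4-dioxaspiro[4.5]dec-7-ene-8-carboxylate | CCOC(=O)C1=C(C)CC2(CC1)OCCO2 | intermediate
3 | (7-methyl-1,4-dioxaspiro[4.5]dec-7-en-8-yl)methanol | CC1=C(CO)CCC2(C1)OCCO2 | intermediate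
4 | [(1S,6R)-1-methylspiro[bicyclo[4.1.0]heptane-3,2'-[1,3]dioxolan]-6-yl]methanol | C[C@]12CC3(OCCO3)CC[C@@]1(CO)C2 | intermediate
5 | (7R)-7-hydroperoxy-7-methyl-9-methylidene-1,4-dioxaspiro[4.6]undecane | C[C@@]1(OO)CC(=C)CCC2(OCCO2)C1 | intermediate
6 | (1R,6R)-1,6-dimethylspiro[7,8-dioxabicyclo[4.2.1]nonane-3,2'-[1,3]dioxolane] | O1CCOC12CC[C@]3(C)C[C@](C)(C2)OO3 | intermediate
7 | (1R,6R)-1,6-dimethyl-7,8-dioxabicyclo[4.2.1]nonan-3-one | O=C2CC[C@]1(C)C[C@](C)(C2)OO1 | intermediate
8 | (1R,7R)-1,7-dimethyl-4,8,9-trioxabicyclo[5.2.1]decan-3-one | O=C2OCC[C@]1(C)C[C@](C)(C2)OO1 | intermediate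
9 | methyl 2-[(3R,5R)-5-(2-hydroxyethyl)-3,5-dimethyl-1,2-dioxolan-3-yl]acetate | OCC[C@]1(C)C[C@](C)(CC(=O)OC)OO1 | intermediate
10 | methyl 2-[(3R,5R)-3,5-dimethyl-5-(2-methylsulfonyloxyethyl)-1,2-dioxolan-3-yl]acetate | CS(=O)(=O)OCC[C@]1(C)C[C@](C)(CC(=O)OC)OO1 | intermediate
11 | methyl 2-[(3R,5S)-5-(2-bromoethyl)-3,5-dimethyl-1,2-dioxolan-3-yl]acetate | BrCC[C@]1(C)C[C@](C)(CC(=O)OC)OO1 | intermediate
12 | 7-bromohept-1-ene | C=CCCCCCBr | starting material
13 | 1-phenyl-1H-tetrazole-5-thiol | Sc1nnnn1-c1ccccc1 | starting material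
14 | 5-(hept-6-en-1-ylsulfanyl)-1-phenyl-1H-tetrazole | C=CCCCCCSc1nnnn1-c1ccccc1 | intermediate
15 | 5-(hept-6-en-1-ylsulfonyl)-1-phenyl-1H-tetrazole | C=CCCCCCS(=O)(=O)c1nnnn1-c1ccccc1 | intermediate
16 | (2E,4E)-hepta-2,4-dienal | CC/C=C/C=C/C=O | starting material
17 | (7E,9E,11E)-tetradeca-1,7,9,11-tetraene | CC/C=C/C=C/C=C/CCCCC=C | intermediate
18 | 9-[(7E,9E,11E)-tetradeca-7,9,11-trien-1-yl]-9-borabicyclo[3.3.1]nonane | CC/C=C/C=C/C=C/CCCCCCB1C2CCCC1CCC2 | intermediate
19 | methyl 2-[(3R,5R)-5-[(9E,11E,13E)-hexadeca-9,11,13-trien-1-yl]-3,5-dimethyl-1,2-dioxolan-3-yl]acetate | CC/C=C/C=C/C=C/CCCCCCCC[C@]1(C)C[C@](C)(CC(=O)OC)OO1 | intermediate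
20 | 2-[(3R,5R)-5-[(9E,11E,13E)-hexadeca-9,11,13-trien-1-yl]-3,5-dimethyl-1,2-dioxolan-3-yl]acetic acid | CC/C=C/C=C/C=C/CCCCCCCC[C@]1(C)C[C@](C)(CC(=O)O)OO1 | target

Total step count: 12. Longest linear sequence: 9 (steps 1–7, 11, 12).

Steps most likely to fail

Step 4 (bears the label "Proposed new method:").
- What may go wrong: enantiomeric purity may erode if 5 re-ionises to a free, achiral tertiary cation. The cation manifold may be captured in its cyclobutyl form. Peroxide may exchange at the ketal, and the hydroperoxide may fragment in a Hock-type reaction.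
- Fallback (known chemistry, from 4 back to 6): TMSBr in CH2Cl2 at −78 °C, the known invertive bromide opening of cyclopropylcarbinols, would give the tertiary homoallylic bromide F1. Silver triflate-assisted perhydrolysis with ethereal H2O2 is known for tertiary halides. The neighbouring methylene group should regenerate the same delocalised cation and hence the same configuration, giving hydroperoxide 5, now isolated. Cycloperoxymercuration with Hg(OAc)2 would close the dioxolane without strong acid to the organomercurial F2. NaBH4/NaOH would then replace mercury by hydrogen to give 6, which is hydrolysed to 7 as in step 4.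

Step 11.
- What may go wrong: oxidative addition may be slow, with β-hydride elimination competing. Low-valent palladium or phosphine may reduce the O–O bond. The phosphate base may epimerise C3 by retro-oxa-Michael reaction, and the triene may be partly hydroborated or isomerised.
- Fallback (from 9 back to 19): Dess–Martin oxidation would give aldehyde F3. A Z-selective Wittig reaction with the ylide of [6-(1,3-dioxolan-2-yl)hexyl]triphenylphosphonium bromide would give the (Z)-alkene F4. Diimide reduction (2-nitrobenzenesulfonylhydrazide, Et3N), which spares O–O bonds, would give the saturated acetal F5. Mild acetal hydrolysis would give aldehyde F6. Horner–Wadsworth–Emmons olefination with lithiated diethyl (2E,4E)-hepta-2,4-dienylphosphonate would then give 19.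

Step 5.
- What may go wrong: the two methylene groups may migrate with poor regioselectivity, or the bridged cycloheptanone may oxidise sluggishly.
- Fallback (from 7 back to 9): kinetic deprotonation at the less hindered C4 with LiHMDS in the presence of TMSCl at −78 °C would give silyl enol ether F7. Ozonolysis with NaBH4 work-up would cut C3=C4 to hydroxy acid F8. Esterification with TMSCHN2 would give 9.

Further compounds
F1 | step 4 | (7R)-7-bromo-7-methyl-9-methylidene-1,4-dioxaspiro[4.6]undecane | C[C@@]1(Br)CC(=C)CCC2(OCCO2)C1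
F2 | step 4 | {[(1R,6R)-1-methylspiro[7,8-dioxabicyclo[4.2.1]nonane-3,2'-[1,3]dioxolan]-6-yl]methyl}mercury acetate | O1CCOC12CC[C@]3(C[Hg]OC(C)=O)C[C@](C)(C2)OO3
F3 | step 11 | methyl 2-[(3R,5S)-3,5-dimethyl-5-(2-oxoethyl)-1,2-dioxolan-3-yl]acetate | O=CC[C@]1(C)C[C@](C)(CC(=O)OC)OO1
F4 | step 11 | methyl 2-[(3R,5R)-5-[(2Z)-8-(1,3-dioxolan-2-yl)oct-2-en-1-yl]-3,5-dimethyl-1,2-dioxolan-3-yl]acetate | O1CCOC1CCCCC/C=C\C[C@]2(C)C[C@](C)(CC(=O)OC)OO2
F5 | step 11 | methyl 2-[(3R,5R)-5-[8-(1,3-dioxolan-2-yl)octyl]-3,5-dimethyl-1,2-dioxolan-3-yl]acetate | O1CCOC1CCCCCCCC[C@]2(C)C[C@](C)(CC(=O)OC)OO2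
F6 | step 11 | methyl 2-[(3R,5R)-3,5-dimethyl-5-(9-oxononyl)-1,2-dioxolan-3-yl]acetate | O=CCCCCCCCC[C@]1(C)C[C@](C)(CC(=O)OC)OO1
F7 | step 5 | (1R,6R)-1,6-dimethyl-3-(trimethylsilyloxy)-7,8-dioxabicyclo[4.2.1]non-3-ene | C[Si](C)(C)OC2=CC[C@]1(C)C[C@](C)(C2)OO1
F8 | step 5 | 2-[(3R,5R)-5-(2-hydroxyethyl)-3,5-dimethyl-1,2-dioxolan-3-yl]acetic acid | OCC[C@]1(C)C[C@](C)(CC(=O)O)OO1
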